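(The numbers were chosen freely; the result is computed.)

Free catalyst meets impurity at 0.0176 /min but starting material at 0.00969 /min, and the impurity step has no way back, so this reckoning takes the impurity's 2.2 mM off the catalyst from the start. That leaves a working catalyst of 8.80 mM at dawn and 4.90 mM in spring.

all flasks: starting material 0.051 M; second substrate 0.0255 M; reagent 0.0510 M; impurity 2.2 mM; time 12 h
- dawn: free catalyst 11 mM
- spring: free catalyst 7.1 mM

    starting material + free catalyst ⇌ catalyst intermediate A (K1 = 2300 /M, k1 = 0.19 /M/min)
    reagent + catalyst intermediate A → free catalyst + target (k2 = 0.094 /M/min)
    second substrate + free catalyst ⇌ catalyst intermediate B (K3 = 1100 /M, k3 = 0.25 /M/min)
    reagent + catalyst intermediate B → free catalyst + second product (k4 = 0.14 /M/min)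
    free catalyst + target ⇌ idle complex, settled at all times (K5 = 38 /M)
    free catalyst + impurity → spent catalyst (k6 = 8.0 /M/min)

- which of these there is most of at the end, counted by the starting material in it, dawn (catalyst intermediate A / target / starting material)
- which of these there is most of at the end, counted by the starting material in it, spring (catalyst intermediate A / target / starting material)
- the largest of these amounts at the end, in percent of the starting material charged, dawn
- the largest of these amounts at the end, in percent of the starting material charged, spring

In the working round, free catalyst binds a substrate and reagent frees it again. The way back from catalyst intermediate A, at 8.26 × 10⁻⁵ /min, is far slower than its reagent step at 0.00479 /min, and the way back from catalyst intermediate B, at 2.27 × 10⁻⁴ /min, is far slower than its reagent step at 0.00714 /min, so both are dropped. Setting entry equal to exit for each intermediate (steady state), with the idle complex set aside in this reckoning, gives the free share of the working catalyst: one over one plus, for each intermediate, its entry rate over its exit rate. At the charge this is 0.255. It depends on the ratios of the substrates to the reagent, and it is assumed to stay constant. Starting material then falls in a pseudo-first-order way, and the thinning constant, the binding rate constant times the free share, is 0.0485 /M/min. The fraction left is the exponential of minus this constant times working catalyst times time. This reckoning leaves 73.5 % at dawn and 84.3 % in spring, so starting material stays the largest pool in both flasks.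

The forecast names starting material for dawn and starting material for spring, at 71 % and 82 %, lower than this reckoning, holding turnover “too slow to consume most of the starting material”.

The simulation gives starting material as the largest at dawn, at 70.1 %, and starting material in spring, at 81.7 %, so the reckoning stands high by 3.4 percentage points and 2.6 points.

Read back from these amounts, the thinning constant is 0.0560 /M/min at dawn and 0.0574 /M/min in spring. The neighbouring spring flask charged with 0.028 M of free catalyst keeps the same substrate-to-reagent ratios, so the reckoned constant carries over to its working catalyst of 25.8 mM and leaves 40.6 % of the starting material. That flask holds 34.8 % of starting material at the end, and there target is the largest pool, at 41.7 %.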